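The flavan is cut at the C8a–O1 bond of ring C. O1 joins the A-ring carbon C8a to C2, a benzylic carbon para to the B-ring pyran oxygen that ionises easily. Closing the ring from the aryl side by copper-catalysed intramolecular O-arylation therefore forms ring C in one operation while the C2–O bond, and with it the (S) configuration set by ketone reduction, stays untouched. The substrate is an (S)-1,3-diarylpropan-1-ol carrying bromine at C8a, a prenyl ether at O7 and two silyl ethers on the fully built B ring. A late Claisen shift then moves the prenyl unit to C6 as the 1,1-dimethylallyl group.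

Key step: step 14

Remark: flavan numbering is used for the target (ring A = C4a–C8a, B ring primed). In the B-ring intermediates the fused dihydropyran is numbered as a chroman, whose C3 becomes the secondary carbinol and whose C6 carries the future C2. 6-Bromovanillin is taken as purchasable.

Step 1
Reactants: 1 2-bromo-4-hydroxy-5-methoxybenzaldehyde (6-bromovanillin); 2 3-chloro-3-methylbut-1-yne
Product: 3 2-bromo-5-methoxy-4-[(2-methylbut-3-yn-2-yl)oxy]benzaldehyde
Conditions: K2CO3, KI (cat.), CuI (cat.), acetone, reflux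
Reagents that add atoms: none
Why: Copper-assisted O-alkylation of the only free phenol by the tertiary propargylic chloride is the standard entry to 1,1-dimethylpropargyl aryl ethers, and the methyl ether on the neighbouring oxygen fixes which oxygen ends up in the pyran ring.

Step 2
Reactants: 3 2-bromo-5-methoxy-4-[(2-methylbut-3-yn-2-yl)oxy]benzaldehyde
Product: 5 5-bromo-8-methoxy-2,2-dimethyl-2H-chromene-6-carbaldehyde, via ortho-allenylphenol 4 (not isolated)
Conditions: PhNEt2, 190 °C
Reagents that add atoms: none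
Why: The aryl propargyl ether Claisen rearrangement can reach only the ortho carbon next to bromine (the other carries OMe), and the allenylphenol should close by 1,5-hydrogen shift and oxa-6π electrocyclisation to the 2,2-dimethylchromene.

Step 3
Reactants: 5 5-bromo-8-methoxy-2,2-dimethyl-2H-chromene-6-carbaldehyde
Product: 6 1-(5-bromo-8-methoxy-2,2-dimethyl-2H-chromen-6-yl)ethan-1-ol (racemic)
Conditions: MeMgBr, THF, 0 °C; aq NH4Cl
Reagents that add atoms: methylmagnesium bromide, C[Mg]Br
Why: Grignard addition to the aldehyde brings in the methyl carbon of the later acetyl group; the new carbinol centre is not controlled and is erased in step 6, and the alcohol oxidation level allows a hydride reagent in step 5.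

Step 4
Reactants: 6 1-(5-bromo-8-methoxy-2,2-dimethyl-2H-chromen-6-yl)ethan-1-ol
Product: 7 1-[(3S,4S)-5-bromo-3,4-epoxy-8-methoxy-2,2-dimethylchroman-6-yl]ethan-1-ol (both carbinol epimers)
Conditions: (S,S)-Jacobsen Mn(salen)Cl (5 mol%), NMO, mCPBA, CH2Cl2, −78 °C
Reagents that add atoms: meta-chloroperoxybenzoic acid (mCPBA), OOC(=O)c1cccc(Cl)c1
Why: Jacobsen epoxidation of the cis-disubstituted chromene alkene, the privileged substrate class for Mn(salen) catalysts, should set the (3S,4S) epoxide by catalyst control with the (S,S) ligand, and the anhydrous NMO/mCPBA protocol leaves the benzylic alcohol alone.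

Step 5
Reactants: 7 1-[(3S,4S)-5-bromo-3,4-epoxy-8-methoxy-2,2-dimethylchroman-6-yl]ethan-1-ol
Product: 8 (3S)-5-bromo-6-(1-hydroxyethyl)-8-methoxy-2,2-dimethylchroman-3-ol (both carbinol epimers)
Conditions: LiAlH4, THF, 0 °C → rt; Fieser work-up
Reagents that add atoms: none
Why: Hydride opening of the epoxide should occur at the benzylic C4, because C3 is shielded by the adjacent gem-dimethyl carbon, so the C3–O bond and its (S) configuration are retained (regioselective epoxide reduction).

Step 6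
Reactants: 8 (3S)-5-bromo-6-(1-hydroxyethyl)-8-methoxy-2,2-dimethylchroman-3-ol
Product: 9 1-[(3S)-5-bromo-3-hydroxy-8-methoxy-2,2-dimethylchroman-6-yl]ethan-1-one
Conditions: activated MnO2, CH2Cl2, rt → reflux
Reagents that add atoms: none
Why: Manganese dioxide oxidises the benzylic carbinol chemoselectively over the hindered aliphatic C3 alcohol, which merges the two carbinol epimers into one aryl methyl ketone.

Step 7
Reactants: 9 1-[(3S)-5-bromo-3-hydroxy-8-methoxy-2,2-dimethylchroman-6-yl]ethan-1-one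
Product: 10 1-[(3S)-5-bromo-3,8-dihydroxy-2,2-dimethylchroman-6-yl]ethan-1-one
Conditions: BBr3, CH2Cl2, −78 → 0 °C; then H2O
Reagents that add atoms: none
Why: Boron tribromide cleaves the aryl methyl ether by bromide attack at methyl, the tertiary chroman C2–O bond is deactivated by the neighbouring borate ester, and the step is placed before any acid-sensitive alkene is present.

Step 8
Reactants: 10 1-[(3S)-5-bromo-3,8-dihydroxy-2,2-dimethylchroman-6-yl]ethan-1-one
Product: 11 1-[(3S)-5-bromo-3,8-bis(tert-butyldimethylsilyloxy)-2,2-dimethylchroman-6-yl]ethan-1-one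
Conditions: TBSOTf, 2,6-lutidine, CH2Cl2, −78 → 0 °C
Reagents that add atoms: tert-butyldimethylsilyl trifluoromethanesulfonate (TBSOTf), CC(C)(C)[Si](C)(C)OS(=O)(=O)C(F)(F)F
Why: The silyl triflate silylates the phenol and the hindered secondary alcohol in one operation, so that both groups fall together to fluoride in the last step.

Step 9
Reactants: 11 1-[(3S)-5-bromo-3,8-bis(tert-butyldimethylsilyloxy)-2,2-dimethylchroman-6-yl]ethan-1-one; 12 tributyl(3-methylbut-2-en-1-yl)stannane
Product: 13 1-[(3S)-3,8-bis(tert-butyldimethylsilyloxy)-2,2-dimethyl-5-(3-methylbut-2-en-1-yl)chroman-6-yl]ethan-1-one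
Conditions: Pd(PPh3)4 (10 mol%), toluene, 110 °C
Reagents that add atoms: none
Why: In this Stille coupling the ortho-acetyl group activates the C–Br bond towards Pd(0), reductive elimination at the unsubstituted allyl terminus should give the linear prenyl arene, and the neutral medium spares both silyl ethers.

Step 10
Reactants: 14 2-bromo-4-hydroxybenzaldehyde; 15 prenyl bromide (1-bromo-3-methylbut-2-ene)
Product: 16 2-bromo-4-[(3-methylbut-2-en-1-yl)oxy]benzaldehyde
Conditions: K2CO3, DMF, rt
Reagents that add atoms: none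
Why: Williamson etherification of the single phenol with the primary allylic bromide gives the O-prenyl ether by SN2 substitution.

Step 11
Reactants: 13 1-[(3S)-3,8-bis(tert-butyldimethylsilyloxy)-2,2-dimethyl-5-(3-methylbut-2-en-1-yl)chroman-6-yl]ethan-1-one; 16 2-bromo-4-[(3-methylbut-2-en-1-yl)oxy]benzaldehyde
Product: 19 (E)-3-[2-bromo-4-(3-methylbut-2-en-1-yloxy)phenyl]-1-[(3S)-3,8-bis(tert-butyldimethylsilyloxy)-2,2-dimethyl-5-(3-methylbut-2-en-1-yl)chroman-6-yl]prop-2-en-1-one, via β-hydroxy ketone 17 (not isolated), via β-mesyloxy ketone 18 (not isolated)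
Conditions: LiHMDS, THF, −78 °C, then 16, aq NH4Cl; crude aldol: MsCl, Et3N, CH2Cl2, 0 °C → rt
Reagents that add atoms: none
Why: A directed aldol addition of the preformed lithium enolate to the non-enolisable aldehyde, followed by mesylation and E1cB elimination, should give the (E)-enone under aprotic conditions that keep the aryl silyl ether.

Step 12
Reactants: 19 (E)-enone
Product: 20 3-[2-bromo-4-(3-methylbut-2-en-1-yloxy)phenyl]-1-[(3S)-3,8-bis(tert-butyldimethylsilyloxy)-2,2-dimethyl-5-(3-methylbut-2-en-1-yl)chroman-6-yl]propan-1-one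
Conditions: [(Ph3P)CuH]6 (5 mol%), PhMe2SiH (1.1 equiv), t-BuOH, toluene, rt
Reagents that add atoms: none
Why: Copper hydride (Stryker-type) conjugate reduction is selective for the enone C=C and leaves the two isolated trisubstituted alkenes, the aryl bromide, the allyl aryl ether and the silyl ethers untouched.

Step 13
Reactants: 20 saturated ketone
Product: 21 (1S)-3-[2-bromo-4-(3-methylbut-2-en-1-yloxy)phenyl]-1-[(3S)-3,8-bis(tert-butyldimethylsilyloxy)-2,2-dimethyl-5-(3-methylbut-2-en-1-yl)chroman-6-yl]propan-1-ol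
Conditions: (R)-Me-CBS (20 mol%), catecholborane, toluene, −78 → −40 °C; MeOH, aq NaHCO3
Reagents that add atoms: none
Why: In this Corey–Bakshi–Shibata reduction the (R)-oxazaborolidine places the aryl group as the large substituent and delivers hydride to the Re face, which should give the (S)-carbinol, and catecholborane does not hydroborate the prenyl alkenes.

Step 14
Reactants: 21 (1S)-bromo alcohol
Product: 22 (2S)-2-[(3S)-3,8-bis(tert-butyldimethylsilyloxy)-2,2-dimethyl-5-(3-methylbut-2-en-1-yl)chroman-6-yl]-7-(3-methylbut-2-en-1-yloxy)chromane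
Conditions: CuI (10 mol%), 3,4,7,8-tetramethyl-1,10-phenanthroline (20 mol%), Cs2CO3, toluene, 110 °C
Reagents that add atoms: none
Why: The caesium alkoxide of the C2 carbinol binds copper(I), the C8a–Br bond is activated at the metal and C–O reductive elimination releases the aryl ether. This is an intramolecular Ullmann-type etherification of an aryl bromide by a secondary alcohol, a known route to chromans and flavans. Ring C closes by forming C8a–O1 in a 6-exo sense at the aryl carbon, held by the three-atom tether. No stereocentre is created: C2 keeps its (S) configuration because the C2–O bond is never broken, which avoids the ionisation that the para-oxygenated B ring would allow under acid or Mitsunobu activation. The step needs selectivity for the C2 hydroxyl, which is the only free OH, and for C–O coupling over loss of hydride from the benzylic alkoxide, which copper and the tethered geometry favour. It also needs the allyl aryl ether and the aryl silyl ether to survive; copper does not ionise the former, and carbonate in toluene rather than an alkoxide base spares the latter.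

Step 15
Reactants: 22 7-O-prenyl flavan
Product: 23 (2S)-2-[(3S)-3,8-bis(tert-butyldimethylsilyloxy)-2,2-dimethyl-5-(3-methylbut-2-en-1-yl)chroman-6-yl]-6-(2-methylbut-3-en-2-yl)chroman-7-ol
Conditions: PhNEt2, 190 °C, sealed tube
Reagents that add atoms: none
Why: The aromatic Claisen rearrangement joins the dimethyl-substituted allyl terminus to an ortho carbon and so gives the 1,1-dimethylallyl group; C6 should be preferred because C8 is wedged between O1 and O7 and migration para to the meta-alkoxy oxygen is also favoured electronically, and the basic solvent suppresses acid-catalysed ring closure of the new phenol.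

Step 16
Reactants: 23 bis-silyl flavan phenol
Product: 24 (2S)-2-[(3S)-3,8-dihydroxy-2,2-dimethyl-5-(3-methylbut-2-en-1-yl)chroman-6-yl]-6-(2-methylbut-3-en-2-yl)chroman-7-ol (CNP0323011.1)
Conditions: TBAF, THF, rt → 45 °C; aq NH4Cl
Reagents that add atoms: none
Why: Fluoride cleaves the aryl and the hindered secondary silyl ether without acid, so the ionisable C2 centre, the ortho-(1,1-dimethylallyl)phenol and the prenyl group are not exposed to cationic conditions.

Compound list

1 | 2-bromo-4-hydroxy-5-methoxybenzaldehyde (6-bromovanillin) | O=Cc1cc(OC)c(O)cc1Br | starting material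
2 | 3-chloro-3-methylbut-1-yne | C#CC(C)(C)Cl | starting material
3 | 2-bromo-5-methoxy-4-[(2-methylbut-3-yn-2-yl)oxy]benzaldehyde | C#CC(C)(C)Oc1cc(Br)c(C=O)cc1OC | intermediate
4 | 2-bromo-4-hydroxy-5-methoxy-3-(3-methylbuta-1,2-dien-1-yl)benzaldehyde (ortho-allenylphenol) | CC(C)=C=Cc1c(O)c(OC)cc(C=O)c1Br | intermediate (not isolated)
5 | 5-bromo-8-methoxy-2,2-dimethyl-2H-chromene-6-carbaldehyde | CC1(C)C=Cc2c(Br)c(C=O)cc(OC)c2O1 | intermediate
6 | 1-(5-bromo-8-methoxy-2,2-dimethyl-2H-chromen-6-yl)ethan-1-ol, racemic | CC(O)c1cc(OC)c2OC(C)(C)C=Cc2c1Br | intermediate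
7 | 1-[(3S,4S)-5-bromo-3,4-epoxy-8-methoxy-2,2-dimethylchroman-6-yl]ethan-1-ol, both carbinol epimers | CC(O)c1cc(OC)c2OC(C)(C)[C@H]3O[C@H]3c2c1Br | intermediate
8 | (3S)-5-bromo-6-(1-hydroxyethyl)-8-methoxy-2,2-dimethylchroman-3-ol, both carbinol epimers | CC(O)c1cc(OC)c2c(c1Br)C[C@H](O)C(C)(C)O2 | intermediate
9 | 1-[(3S)-5-bromo-3-hydroxy-8-methoxy-2,2-dimethylchroman-6-yl]ethan-1-one | CC(=O)c1cc(OC)c2c(c1Br)C[C@H](O)C(C)(C)O2 | intermediate
10 | 1-[(3S)-5-bromo-3,8-dihydroxy-2,2-dimethylchroman-6-yl]ethan-1-one | CC(=O)c1cc(O)c2c(c1Br)C[C@H](O)C(C)(C)O2 | intermediate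
11 | 1-[(3S)-5-bromo-3,8-bis(tert-butyldimethylsilyloxy)-2,2-dimethylchroman-6-yl]ethan-1-one | CC(=O)c1cc(O[Si](C)(C)C(C)(C)C)c2c(c1Br)C[C@H](O[Si](C)(C)C(C)(C)C)C(C)(C)O2 | intermediate
12 | tributyl(3-methylbut-2-en-1-yl)stannane | CC(C)=CC[Sn](CCCC)(CCCC)CCCC | starting material
13 | 1-[(3S)-3,8-bis(tert-butyldimethylsilyloxy)-2,2-dimethyl-5-(3-methylbut-2-en-1-yl)chroman-6-yl]ethan-1-one (B-ring methyl ketone) | CC(=O)c1cc(O[Si](C)(C)C(C)(C)C)c2c(c1CC=C(C)C)C[C@H](O[Si](C)(C)C(C)(C)C)C(C)(C)O2 | intermediate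
14 | 2-bromo-4-hydroxybenzaldehyde | O=Cc1ccc(O)cc1Br | starting material
15 | prenyl bromide (1-bromo-3-methylbut-2-ene) | CC(C)=CCBr | starting material
16 | 2-bromo-4-[(3-methylbut-2-en-1-yl)oxy]benzaldehyde | O=Cc1ccc(OCC=C(C)C)cc1Br | intermediate
17 | β-hydroxy ketone: 3-[2-bromo-4-(prenyloxy)phenyl]-3-hydroxy-1-[B-ring aryl]propan-1-one, both carbinol epimers | O=C(CC(O)c1ccc(OCC=C(C)C)cc1Br)c1cc(O[Si](C)(C)C(C)(C)C)c2c(c1CC=C(C)C)C[C@H](O[Si](C)(C)C(C)(C)C)C(C)(C)O2 | intermediate (not isolated)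
18 | β-mesyloxy ketone: methanesulfonate of 17 | O=C(CC(OS(C)(=O)=O)c1ccc(OCC=C(C)C)cc1Br)c1cc(O[Si](C)(C)C(C)(C)C)c2c(c1CC=C(C)C)C[C@H](O[Si](C)(C)C(C)(C)C)C(C)(C)O2 | intermediate (not isolated)
19 | (E)-3-[2-bromo-4-(prenyloxy)phenyl]-1-[(3S)-3,8-bis(TBSO)-2,2-dimethyl-5-prenylchroman-6-yl]prop-2-en-1-one | O=C(/C=C/c1ccc(OCC=C(C)C)cc1Br)c1cc(O[Si](C)(C)C(C)(C)C)c2c(c1CC=C(C)C)C[C@H](O[Si](C)(C)C(C)(C)C)C(C)(C)O2 | intermediate
20 | 3-[2-bromo-4-(prenyloxy)phenyl]-1-[(3S)-3,8-bis(TBSO)-2,2-dimethyl-5-prenylchroman-6-yl]propan-1-one | O=C(CCc1ccc(OCC=C(C)C)cc1Br)c1cc(O[Si](C)(C)C(C)(C)C)c2c(c1CC=C(C)C)C[C@H](O[Si](C)(C)C(C)(C)C)C(C)(C)O2 | intermediate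
21 | (1S)-3-[2-bromo-4-(prenyloxy)phenyl]-1-[(3S)-3,8-bis(TBSO)-2,2-dimethyl-5-prenylchroman-6-yl]propan-1-ol | O[C@H](c1cc(O[Si](C)(C)C(C)(C)C)c2c(c1CC=C(C)C)C[C@H](O[Si](C)(C)C(C)(C)C)C(C)(C)O2)CCc1ccc(OCC=C(C)C)cc1Br | intermediate
22 | (2S)-2-[(3S)-3,8-bis(TBSO)-2,2-dimethyl-5-prenylchroman-6-yl]-7-(prenyloxy)chromane | CC(C)=CCOc1ccc2c(c1)O[C@H](c1cc(O[Si](C)(C)C(C)(C)C)c3c(c1CC=C(C)C)C[C@H](O[Si](C)(C)C(C)(C)C)C(C)(C)O3)CC2 | intermediate
23 | (2S)-2-[(3S)-3,8-bis(TBSO)-2,2-dimethyl-5-prenylchroman-6-yl]-6-(2-methylbut-3-en-2-yl)chroman-7-ol | C=CC(C)(C)c1cc2c(cc1O)O[C@H](c1cc(O[Si](C)(C)C(C)(C)C)c3c(c1CC=C(C)C)C[C@H](O[Si](C)(C)C(C)(C)C)C(C)(C)O3)CC2 | intermediate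
24 | (2S)-2-[(3S)-3,8-dihydroxy-2,2-dimethyl-5-(3-methylbut-2-en-1-yl)chroman-6-yl]-6-(2-methylbut-3-en-2-yl)chroman-7-ol | C=CC(C)(C)c1cc2c(cc1O)O[C@H](c1cc(O)c3c(c1CC=C(C)C)C[C@H](O)C(C)(C)O3)CC2 | target

Total step count: 16. Longest linear sequence: 15 (steps 1–9, then 11–16); step 10 is the one-step side branch.

Steps most likely to fail

Step 14. The copper alkoxide may engage the C8a–Br bond too slowly. Reduction of the bromide, loss of hydride from the benzylic alkoxide to give the ketone, or silyl transfer from the aryl silyl ether under hot carbonate could then outrun ring closure. The fallback closes the other bond of the same oxygen bridge with inversion; it sets out from ketone 20 and comes back at flavan 22. Reduction of 20 with (S)-Me-CBS and catecholborane should give the (R)-carbinol epimer of 21, bromo alcohol F1. Miyaura borylation (B2pin2, PdCl2(dppf), KOAc, dioxane, 80 °C) should give the aryl pinacol boronate F2. Oxidation with NaBO3·4H2O in THF–water should give the C8a phenol F3. Mitsunobu cyclisation (PPh3, DIAD, THF, 0 °C) then displaces the activated C2 hydroxyl by the phenol with inversion and gives 22. This path accepts the danger of partial ionisation at C2, which is why it is held in reserve.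

Step 15. Site selectivity may be incomplete, with part of the allyl unit migrating to C8. The ortho-(1,1-dimethylallyl)phenol may also react further on heating, by ring closure onto its alkene or by loss of the C5 unit. The fallback carries out the sigmatropic shift before ring C exists; it sets out from ketone 20 and comes back at target 24. Heating 20 in PhNEt2 at 190 °C should give the rearranged phenol ketone F4; the competing ortho carbon is then flanked by bromine instead of O1, and any isomer is removed before the stereocentre is set. Silylation (TBSOTf, 2,6-lutidine) gives the tris-silyl ketone F5. Reduction with (R)-Me-CBS and catecholborane gives the (S)-carbinol F6. Copper-catalysed ring closure under the conditions of step 14 gives the tris-silyl flavan F7, which no longer contains an allyl aryl ether. TBAF then removes the three silyl groups and gives 24.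

Step 9. Transmetalation at the doubly ortho-substituted bromide may be slow, leading to protodebromination. Part of the coupling may also run through the substituted allyl terminus and give the 1,1-dimethylallyl isomer. The fallback installs the prenyl group in two stages; it sets out from bromide 11 and comes back at ketone 13. Stille coupling of 11 with allyltributylstannane (Pd(PPh3)4, toluene, 110 °C), which has no regiochemical ambiguity and a smaller nucleophile, should give the allyl ketone F8. Cross-metathesis with 2-methylbut-2-ene (Grubbs second-generation catalyst, CH2Cl2/2-methylbut-2-ene, 40 °C) then converts the allyl into the prenyl group and gives 13.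

Further compounds
F1 | step 14 | (1R)-3-[2-bromo-4-(prenyloxy)phenyl]-1-[(3S)-3,8-bis(TBSO)-2,2-dimethyl-5-prenylchroman-6-yl]propan-1-ol | O[C@@H](c1cc(O[Si](C)(C)C(C)(C)C)c2c(c1CC=C(C)C)C[C@H](O[Si](C)(C)C(C)(C)C)C(C)(C)O2)CCc1ccc(OCC=C(C)C)cc1Br
F2 | step 14 | (1R)-1-[(3S)-3,8-bis(TBSO)-2,2-dimethyl-5-prenylchroman-6-yl]-3-[4-(prenyloxy)-2-(4,4,5,5-tetramethyl-1,3,2-dioxaborolan-2-yl)phenyl]propan-1-ol | O[C@@H](c1cc(O[Si](C)(C)C(C)(C)C)c2c(c1CC=C(C)C)C[C@H](O[Si](C)(C)C(C)(C)C)C(C)(C)O2)CCc1ccc(OCC=C(C)C)cc1B1OC(C)(C)C(C)(C)O1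
F3 | step 14 | 2-{(3R)-3-[(3S)-3,8-bis(TBSO)-2,2-dimethyl-5-prenylchroman-6-yl]-3-hydroxypropyl}-5-(prenyloxy)phenol | O[C@@H](c1cc(O[Si](C)(C)C(C)(C)C)c2c(c1CC=C(C)C)C[C@H](O[Si](C)(C)C(C)(C)C)C(C)(C)O2)CCc1ccc(OCC=C(C)C)cc1O
F4 | step 15 | 3-[2-bromo-4-hydroxy-5-(2-methylbut-3-en-2-yl)phenyl]-1-[(3S)-3,8-bis(TBSO)-2,2-dimethyl-5-prenylchroman-6-yl]propan-1-one | O=C(CCc1cc(C(C)(C)C=C)c(O)cc1Br)c1cc(O[Si](C)(C)C(C)(C)C)c2c(c1CC=C(C)C)C[C@H](O[Si](C)(C)C(C)(C)C)C(C)(C)O2
F5 | step 15 | 3-[2-bromo-4-(TBSO)-5-(2-methylbut-3-en-2-yl)phenyl]-1-[(3S)-3,8-bis(TBSO)-2,2-dimethyl-5-prenylchroman-6-yl]propan-1-one | O=C(CCc1cc(C(C)(C)C=C)c(O[Si](C)(C)C(C)(C)C)cc1Br)c1cc(O[Si](C)(C)C(C)(C)C)c2c(c1CC=C(C)C)C[C@H](O[Si](C)(C)C(C)(C)C)C(C)(C)O2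
F6 | step 15 | (1S)-3-[2-bromo-4-(TBSO)-5-(2-methylbut-3-en-2-yl)phenyl]-1-[(3S)-3,8-bis(TBSO)-2,2-dimethyl-5-prenylchroman-6-yl]propan-1-ol | O[C@H](c1cc(O[Si](C)(C)C(C)(C)C)c2c(c1CC=C(C)C)C[C@H](O[Si](C)(C)C(C)(C)C)C(C)(C)O2)CCc1cc(C(C)(C)C=C)c(O[Si](C)(C)C(C)(C)C)cc1Br
F7 | step 15 | (2S)-2-[(3S)-3,8-bis(TBSO)-2,2-dimethyl-5-prenylchroman-6-yl]-7-(TBSO)-6-(2-methylbut-3-en-2-yl)chromane | C=CC(C)(C)c1cc2c(cc1O[Si](C)(C)C(C)(C)C)O[C@H](c1cc(O[Si](C)(C)C(C)(C)C)c3c(c1CC=C(C)C)C[C@H](O[Si](C)(C)C(C)(C)C)C(C)(C)O3)CC2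
F8 | step 9 | 1-[(3S)-5-allyl-3,8-bis(tert-butyldimethylsilyloxy)-2,2-dimethylchroman-6-yl]ethan-1-one | CC(=O)c1cc(O[Si](C)(C)C(C)(C)C)c2c(c1CC=C)C[C@H](O[Si](C)(C)C(C)(C)C)C(C)(C)O2
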